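**Plan**

1. Retrosynthetic cuts, last-made first: (a) O5–CH3 of the flavanone and the three benzyl–O bonds of the flavone half (one BCl3 unmasking); (b) C4–C4a, opening ring C of the flavanone to a 3-aryl-3-(3,5-dimethoxyphenoxy)propanoic acid; (c) O1–C2 (Mitsunobu); (d) the C3–C4 unit (diazoacetate homologation of an aldehyde); (e) the diaryl ether O–C bond (SNAr); (f) the pyranone ring of the flavone half (chalcone route).
2. Forward: the benzylated flavone with a free 3'-OH is built first and joined to 4-fluorobenzaldehyde. The chain O1–C2–C3–C4 is then assembled on the aldehyde carbon, and ring C of the flavanone is closed last onto ring A, before one global deprotection.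
3. Enabling feature: ring A is a phloroglucinol ring in which C4a lies ortho to O1, ortho to the C5 oxygen and para to the C7 oxygen. In the 3,5-dimethoxyphenyl ether the two carbons ortho to O1 are equivalent, so acylation by C4 gives one ring and one regioisomer without a directing group.
4. The new C4=O then singles out the peri C5 methoxy group for chelation-controlled cleavage, so the 5-OH/7-OMe pattern needs no protecting-group differentiation.
5. Stereochemistry: C2 (S, as the SMILES descriptor requires) comes from a Noyori hydrogenation of the β-keto ester to the (R)-carbinol followed by Mitsunobu inversion; no later step breaks a bond at C2.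

Key step: step 8

**Route**

Step 1
Reactants: 1 1-[2,4-bis(benzyloxy)-6-hydroxyphenyl]ethan-1-one; 2 4-(benzyloxy)-3-hydroxybenzaldehyde
Product: 3 (2E)-1-[2,4-bis(benzyloxy)-6-hydroxyphenyl]-3-[4-(benzyloxy)-3-hydroxyphenyl]prop-2-en-1-one
Conditions: KOH (50% aq., excess), EtOH, rt; then 1 M HCl
Reagents that add atoms: none
Why: Claisen–Schmidt (crossed aldol) condensation, in which the methyl ketone enolate adds to the non-enolisable aldehyde and E1cB loss of water gives the conjugated E-enone under thermodynamic control, the meta-phenoxide of 2 not being conjugated with the formyl group; no stereocenter is formed.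

Step 2
Reactants: 3 (2E)-1-[2,4-bis(benzyloxy)-6-hydroxyphenyl]-3-[4-(benzyloxy)-3-hydroxyphenyl]prop-2-en-1-one
Product: 5 5,7-bis(benzyloxy)-2-[4-(benzyloxy)-3-hydroxyphenyl]-4H-chromen-4-one, via racemic flavanone 4 (not isolated)
Conditions: I2 (10 mol%), DMSO, 130 °C
Reagents that add atoms: none
Why: Iodine-catalysed oxidative cyclisation of a 2'-hydroxychalcone, in which oxa-Michael closure to flavanone 4, iodination at C3 and loss of HI give the flavone while DMSO reoxidises HI to I2, conditions that aryl benzyl ethers and a free ring B phenol should tolerate; the stereocenter of 4 is destroyed again.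

Step 3
Reactants: 5 5,7-bis(benzyloxy)-2-[4-(benzyloxy)-3-hydroxyphenyl]-4H-chromen-4-one; 6 4-fluorobenzaldehyde
Product: 7 4-{2-(benzyloxy)-5-[5,7-bis(benzyloxy)-4-oxo-4H-chromen-2-yl]phenoxy}benzaldehyde
Conditions: K2CO3, DMF, 110 °C
Reagents that add atoms: none
Why: Nucleophilic aromatic substitution (addition–elimination through a Meisenheimer adduct), in which the phenoxide of 5 displaces fluoride para to the formyl group, the only acceptor-activated aryl halide present, while the flavone and the benzyl ethers are inert to carbonate.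

Step 4
Reactants: 7 4-{2-(benzyloxy)-5-[5,7-bis(benzyloxy)-4-oxo-4H-chromen-2-yl]phenoxy}benzaldehyde; 8 ethyl diazoacetate
Product: 9 ethyl 3-(4-{2-(benzyloxy)-5-[5,7-bis(benzyloxy)-4-oxo-4H-chromen-2-yl]phenoxy}phenyl)-3-oxopropanoate
Conditions: SnCl2 (20 mol%), CH2Cl2, rt
Reagents that add atoms: none
Why: Roskamp homologation, in which SnCl2 activates the aldehyde for attack by the diazo carbon and loss of N2 with 1,2-hydride shift gives the β-keto ester, while the far less electrophilic vinylogous-ester carbonyl of the flavone should not react.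

Step 5
Reactants: 9 ethyl 3-(4-{2-(benzyloxy)-5-[5,7-bis(benzyloxy)-4-oxo-4H-chromen-2-yl]phenoxy}phenyl)-3-oxopropanoate
Product: 10 ethyl (3R)-3-(4-{2-(benzyloxy)-5-[5,7-bis(benzyloxy)-4-oxo-4H-chromen-2-yl]phenoxy}phenyl)-3-hydroxypropanoate
Conditions: [RuCl(p-cymene)((S)-SEGPHOS)]Cl (1 mol%), H2 (30 bar), EtOH/CH2Cl2, 50 °C
Reagents that add atoms: none
Why: Noyori asymmetric hydrogenation of a β-keto ester, in which the substrate chelates ruthenium through both carbonyl oxygens and the (S)-configured biaryl bisphosphine directs hydride to the ketone face that gives the (R)-carbinol of aryl β-keto esters (catalyst control; the descriptor is R because aryl outranks CH2CO2Et), a catalyst type that should leave aryl benzyl ethers, the diaryl ether and the flavone untouched.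

Step 6
Reactants: 10 ethyl (3R)-3-(4-{2-(benzyloxy)-5-[5,7-bis(benzyloxy)-4-oxo-4H-chromen-2-yl]phenoxy}phenyl)-3-hydroxypropanoate; 11 3,5-dimethoxyphenol
Product: 12 ethyl (3S)-3-(4-{2-(benzyloxy)-5-[5,7-bis(benzyloxy)-4-oxo-4H-chromen-2-yl]phenoxy}phenyl)-3-(3,5-dimethoxyphenoxy)propanoate
Conditions: PPh3, DIAD, toluene, 0 °C to rt
Reagents that add atoms: none
Why: Mitsunobu etherification, in which the carbinol is activated as its alkoxyphosphonium ion and displaced by the phenoxide of 11 in an SN2 step, so that C3 is inverted from R to S, the C2 configuration of the target, the symmetric phenol being able to give only one ether.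

Step 7
Reactants: 12 ethyl (3S)-3-(4-{2-(benzyloxy)-5-[5,7-bis(benzyloxy)-4-oxo-4H-chromen-2-yl]phenoxy}phenyl)-3-(3,5-dimethoxyphenoxy)propanoate
Product: 13 (3S)-3-(4-{2-(benzyloxy)-5-[5,7-bis(benzyloxy)-4-oxo-4H-chromen-2-yl]phenoxy}phenyl)-3-(3,5-dimethoxyphenoxy)propanoic acid
Conditions: LiOH·H2O (2 equiv), THF/H2O, 0 °C; then 1 M HCl to pH 3
Reagents that add atoms: lithium hydroxide, [Li+].[OH-]
Why: Ester saponification (BAc2) at 0 °C, in which hydroxide should add to the ester carbonyl faster than it deprotonates the α-CH2, so that E1cB loss of the β-aryloxy group is avoided and the stereocenter, which carries no acidic hydrogen, is not affected.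

Step 8
Reactants: 13 (3S)-3-(4-{2-(benzyloxy)-5-[5,7-bis(benzyloxy)-4-oxo-4H-chromen-2-yl]phenoxy}phenyl)-3-(3,5-dimethoxyphenoxy)propanoic acid
Product: 15 (2S)-2-(4-{2-(benzyloxy)-5-[5,7-bis(benzyloxy)-4-oxo-4H-chromen-2-yl]phenoxy}phenyl)-5,7-dimethoxy-2,3-dihydro-4H-chromen-4-one, via mixed trifluoroacetic anhydride 14 (not isolated)
Conditions: (CF3CO)2O (1.5 equiv), CH2Cl2, 0 °C to rt
Reagents that add atoms: none
Why: (CF3CO)2O converts the acid into the mixed anhydride 14, whose acyl carbon (C4) is attacked by the carbon ortho to O1 of the 3,5-dimethoxyphenyl ether (C4a) to give a Wheland intermediate that rearomatises with loss of CF3CO2H (intramolecular electrophilic aromatic substitution). The closest known reaction type is the anhydride- or acid-mediated Friedel–Crafts cyclisation of 3-aryloxypropanoic acids to chroman-4-ones. Ring C closes as a six-membered ring in the 6-exo-trig mode at the acyl carbon, with the arene bond C4a–C8a inside the new ring. No stereocenter is formed, and C2 should keep the S configuration from step 6 because neither its C–H nor its C–O bond is involved and no base is present. The step needs regioselectivity on ring A and chemoselectivity among five arenes: the two carbons ortho to O1 are equivalent and the para carbon cannot be reached by the three-atom tether, so only one chromanone can form, and this position, activated by three oxygens, should outrun the carbonyl-deactivated flavone rings and the ring B positions meta to the aryloxy group. It also needs the benzylic C2–O1 bond to stay intact, which the absence of a Lewis acid and the low temperature should secure.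

Step 9
Reactants: 15 (2S)-2-(4-{2-(benzyloxy)-5-[5,7-bis(benzyloxy)-4-oxo-4H-chromen-2-yl]phenoxy}phenyl)-5,7-dimethoxy-2,3-dihydro-4H-chromen-4-one
Product: 16 (2S)-2-{4-[5-(5,7-dihydroxy-4-oxo-4H-chromen-2-yl)-2-hydroxyphenoxy]phenyl}-5-hydroxy-7-methoxy-2,3-dihydro-4H-chromen-4-one
Conditions: BCl3 (1 M in CH2Cl2, 10 equiv), pentamethylbenzene (10 equiv), CH2Cl2, −78 °C then 0 °C; aq. work-up
Reagents that add atoms: none
Why: Lewis-acid debenzylation combined with chelation-controlled demethylation, in which BCl3 with pentamethylbenzene as benzyl-cation scavenger cleaves the three aryl benzyl ethers at −78 °C and, on warming, the boron chelate between the C4 carbonyl and O5 of the flavanone directs chloride to the peri O5–CH3 only, so that the C7 methoxy group, the diaryl ether and C2 (no base, no enolisation) should survive.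

**Compound list**

1 | 1-[2,4-bis(benzyloxy)-6-hydroxyphenyl]ethan-1-one | CC(=O)c1c(O)cc(OCc2ccccc2)cc1OCc1ccccc1 | starting material
2 | 4-(benzyloxy)-3-hydroxybenzaldehyde | O=Cc1ccc(OCc2ccccc2)c(O)c1 | starting material
3 | (2E)-1-[2,4-bis(benzyloxy)-6-hydroxyphenyl]-3-[4-(benzyloxy)-3-hydroxyphenyl]prop-2-en-1-one | O=C(/C=C/c1ccc(OCc2ccccc2)c(O)c1)c1c(O)cc(OCc2ccccc2)cc1OCc1ccccc1 | intermediate
4 | rac-5,7-bis(benzyloxy)-2-[4-(benzyloxy)-3-hydroxyphenyl]-2,3-dihydro-4H-chromen-4-one | O=C1CC(c2ccc(OCc3ccccc3)c(O)c2)Oc2cc(OCc3ccccc3)cc(OCc3ccccc3)c21 | intermediate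
5 | 5,7-bis(benzyloxy)-2-[4-(benzyloxy)-3-hydroxyphenyl]-4H-chromen-4-one | O=c1cc(-c2ccc(OCc3ccccc3)c(O)c2)oc2cc(OCc3ccccc3)cc(OCc3ccccc3)c12 | intermediate
6 | 4-fluorobenzaldehyde | O=Cc1ccc(F)cc1 | starting material
7 | 4-{2-(benzyloxy)-5-[5,7-bis(benzyloxy)-4-oxo-4H-chromen-2-yl]phenoxy}benzaldehyde | O=Cc1ccc(Oc2cc(-c3cc(=O)c4c(OCc5ccccc5)cc(OCc5ccccc5)cc4o3)ccc2OCc2ccccc2)cc1 | intermediate
8 | ethyl diazoacetate | CCOC(=O)C=[N+]=[N-] | starting material
9 | ethyl 3-(4-{2-(benzyloxy)-5-[5,7-bis(benzyloxy)-4-oxo-4H-chromen-2-yl]phenoxy}phenyl)-3-oxopropanoate | CCOC(=O)CC(=O)c1ccc(Oc2cc(-c3cc(=O)c4c(OCc5ccccc5)cc(OCc5ccccc5)cc4o3)ccc2OCc2ccccc2)cc1 | intermediate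
10 | ethyl (3R)-3-(4-{2-(benzyloxy)-5-[5,7-bis(benzyloxy)-4-oxo-4H-chromen-2-yl]phenoxy}phenyl)-3-hydroxypropanoate | CCOC(=O)C[C@@H](O)c1ccc(Oc2cc(-c3cc(=O)c4c(OCc5ccccc5)cc(OCc5ccccc5)cc4o3)ccc2OCc2ccccc2)cc1 | intermediate
11 | 3,5-dimethoxyphenol | COc1cc(O)cc(OC)c1 | starting material
12 | ethyl (3S)-3-(4-{2-(benzyloxy)-5-[5,7-bis(benzyloxy)-4-oxo-4H-chromen-2-yl]phenoxy}phenyl)-3-(3,5-dimethoxyphenoxy)propanoate | CCOC(=O)C[C@H](Oc1cc(OC)cc(OC)c1)c1ccc(Oc2cc(-c3cc(=O)c4c(OCc5ccccc5)cc(OCc5ccccc5)cc4o3)ccc2OCc2ccccc2)cc1 | intermediate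
13 | (3S)-3-(4-{2-(benzyloxy)-5-[5,7-bis(benzyloxy)-4-oxo-4H-chromen-2-yl]phenoxy}phenyl)-3-(3,5-dimethoxyphenoxy)propanoic acid | OC(=O)C[C@H](Oc1cc(OC)cc(OC)c1)c1ccc(Oc2cc(-c3cc(=O)c4c(OCc5ccccc5)cc(OCc5ccccc5)cc4o3)ccc2OCc2ccccc2)cc1 | intermediate
14 | (3S)-3-(4-{2-(benzyloxy)-5-[5,7-bis(benzyloxy)-4-oxo-4H-chromen-2-yl]phenoxy}phenyl)-3-(3,5-dimethoxyphenoxy)propanoic trifluoroacetic anhydride | O=C(C[C@H](Oc1cc(OC)cc(OC)c1)c1ccc(Oc2cc(-c3cc(=O)c4c(OCc5ccccc5)cc(OCc5ccccc5)cc4o3)ccc2OCc2ccccc2)cc1)OC(=O)C(F)(F)F | intermediate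
15 | (2S)-2-(4-{2-(benzyloxy)-5-[5,7-bis(benzyloxy)-4-oxo-4H-chromen-2-yl]phenoxy}phenyl)-5,7-dimethoxy-2,3-dihydro-4H-chromen-4-one | COc1cc(OC)c2c(c1)O[C@H](c1ccc(Oc3cc(-c4cc(=O)c5c(OCc6ccccc6)cc(OCc6ccccc6)cc5o4)ccc3OCc3ccccc3)cc1)CC2=O | intermediate
16 | (2S)-2-{4-[5-(5,7-dihydroxy-4-oxo-4H-chromen-2-yl)-2-hydroxyphenoxy]phenyl}-5-hydroxy-7-methoxy-2,3-dihydro-4H-chromen-4-one | COc1cc(O)c2c(c1)O[C@H](c1ccc(Oc3cc(-c4cc(=O)c5c(O)cc(O)cc5o4)ccc3O)cc1)CC2=O | target

Total step count: 9. Longest linear sequence: 9 steps (from 1 or 2 to 16).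

**Steps most likely to fail**

Step 8. What may go wrong is acid-promoted heterolysis of the benzylic C2–O1 bond before the acylation (loss of configuration, elimination to the cinnamic acid, C-alkylation of ring A), or competing C-trifluoroacetylation of ring A. The fallback gives up the acylative closure and makes the flavanone by enantioselective conjugate arylation of a preformed chromone. It sets out from 5. Ullmann etherification with 1-bromo-4-iodobenzene (CuI, picolinic acid, K3PO4, DMSO, 90 °C; the iodide should react selectively) should give 5,7-bis(benzyloxy)-2-[4-(benzyloxy)-3-(4-bromophenoxy)phenyl]-4H-chromen-4-one F1. Borylation (Pd(OAc)2, XPhos, B2(OH)4, KOAc, EtOH, 80 °C) should give (4-{2-(benzyloxy)-5-[5,7-bis(benzyloxy)-4-oxo-4H-chromen-2-yl]phenoxy}phenyl)boronic acid F2. Rhodium-catalysed Hayashi–Miyaura 1,4-addition of the boronic acid to purchasable 5,7-dimethoxy-4H-chromen-4-one ([Rh(OH)(cod)]2, an electron-poor atropisomeric bisphosphine in the enantiomer that gives the 2S product, toluene/H2O, 40 °C) should then give 15, where the route is rejoined before step 9.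

Step 6. What may go wrong is E2 dehydration of the activated β-hydroxy ester to the cinnamate, and partial loss of configuration through an ion-pair pathway at the p-aryloxybenzylic carbon. The fallback forms the aryl ether at the oxygen–aryl bond, with retention, on a substrate that carries the carboxyl as a terminal alkene. It sets out from 7. Brown allylation with (−)-B-allyldiisopinocampheylborane (Et2O, −78 °C; NaBO3 work-up) should give 5,7-bis(benzyloxy)-2-[4-(benzyloxy)-3-{4-[(1S)-1-hydroxybut-3-en-1-yl]phenoxy}phenyl]-4H-chromen-4-one F3. Copper-catalysed O-arylation with 1-iodo-3,5-dimethoxybenzene (CuI, 3,4,7,8-tetramethyl-1,10-phenanthroline, Cs2CO3, toluene, 110 °C), which does not touch the C–O bond at the stereocenter, should give 5,7-bis(benzyloxy)-2-[4-(benzyloxy)-3-{4-[(1S)-1-(3,5-dimethoxyphenoxy)but-3-en-1-yl]phenoxy}phenyl]-4H-chromen-4-one F4. Lemieux–Johnson cleavage (OsO4 cat., NaIO4, 2,6-lutidine, dioxane/H2O) should give (3S)-3-(4-{2-(benzyloxy)-5-[5,7-bis(benzyloxy)-4-oxo-4H-chromen-2-yl]phenoxy}phenyl)-3-(3,5-dimethoxyphenoxy)propanal F5. Pinnick oxidation (NaClO2, NaH2PO4, 2-methylbut-2-ene, t-BuOH/H2O) should then give the acid 13, where the route is rejoined before step 8; steps 4, 5 and 7 are bypassed as well.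

Step 9. What may go wrong is Lewis-acid-induced opening of ring C at the benzylic C2–O1 bond (racemisation through the chalcone), C-benzylation of the phloroglucinol rings by benzyl cations that escape the scavenger, or loss of the C7 methyl group. The fallback removes the benzyl groups reductively and leaves a single, milder chelation-directed demethylation. It sets out from 15. Hydrogenolysis (H2 1 atm, Pd/C, THF/EtOAc, rt) should give (2S)-2-{4-[5-(5,7-dihydroxy-4-oxo-4H-chromen-2-yl)-2-hydroxyphenoxy]phenyl}-5,7-dimethoxy-2,3-dihydro-4H-chromen-4-one F6. MgI2 etherate (MgI2·OEt2, THF, 50 °C), which chelates C4=O and O5 and delivers iodide to the peri methyl group only, should then give 16.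

Further compounds
F1 | step 8 | 5,7-bis(benzyloxy)-2-[4-(benzyloxy)-3-(4-bromophenoxy)phenyl]-4H-chromen-4-one | Brc1ccc(Oc2cc(-c3cc(=O)c4c(OCc5ccccc5)cc(OCc5ccccc5)cc4o3)ccc2OCc2ccccc2)cc1
F2 | step 8 | (4-{2-(benzyloxy)-5-[5,7-bis(benzyloxy)-4-oxo-4H-chromen-2-yl]phenoxy}phenyl)boronic acid | OB(O)c1ccc(Oc2cc(-c3cc(=O)c4c(OCc5ccccc5)cc(OCc5ccccc5)cc4o3)ccc2OCc2ccccc2)cc1
F3 | step 6 | 5,7-bis(benzyloxy)-2-[4-(benzyloxy)-3-{4-[(1S)-1-hydroxybut-3-en-1-yl]phenoxy}phenyl]-4H-chromen-4-one | C=CC[C@H](O)c1ccc(Oc2cc(-c3cc(=O)c4c(OCc5ccccc5)cc(OCc5ccccc5)cc4o3)ccc2OCc2ccccc2)cc1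
F4 | step 6 | 5,7-bis(benzyloxy)-2-[4-(benzyloxy)-3-{4-[(1S)-1-(3,5-dimethoxyphenoxy)but-3-en-1-yl]phenoxy}phenyl]-4H-chromen-4-one | C=CC[C@H](Oc1cc(OC)cc(OC)c1)c1ccc(Oc2cc(-c3cc(=O)c4c(OCc5ccccc5)cc(OCc5ccccc5)cc4o3)ccc2OCc2ccccc2)cc1
F5 | step 6 | (3S)-3-(4-{2-(benzyloxy)-5-[5,7-bis(benzyloxy)-4-oxo-4H-chromen-2-yl]phenoxy}phenyl)-3-(3,5-dimethoxyphenoxy)propanal | O=CC[C@H](Oc1cc(OC)cc(OC)c1)c1ccc(Oc2cc(-c3cc(=O)c4c(OCc5ccccc5)cc(OCc5ccccc5)cc4o3)ccc2OCc2ccccc2)cc1
F6 | step 9 | (2S)-2-{4-[5-(5,7-dihydroxy-4-oxo-4H-chromen-2-yl)-2-hydroxyphenoxy]phenyl}-5,7-dimethoxy-2,3-dihydro-4H-chromen-4-one | COc1cc(OC)c2c(c1)O[C@H](c1ccc(Oc3cc(-c4cc(=O)c5c(O)cc(O)cc5o4)ccc3O)cc1)CC2=O
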